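**Plan**
Retrosynthesis: cut C8=CH2 and C14=C15 (double methylenation), then C12=C13 (Wittig), then the C3–C4 bond of ring A, then C4=C5 of a butenolide (Horner–Wadsworth–Emmons) and the C6–O bond, then C10–C1 and C10–CH3 (enolate alkylations) and C9–C11 (conjugate addition).
Forward: ring B is bought as p-benzoquinone mono(ethylene ketal) 1 (ketal carbon = C8, carbonyl = C5). C9 and C10 are substituted, a butenolide is fused onto C5–C6 as a temporary ring, ring A is closed last, methanol opens the lactone, and the side chain and C8 methylene are finished.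
Enabling feature: the carboxyl carbon on C4 and the oxygen on C6 are 1,4-related through C4–C5–C6, so the target hides a furan-2(5H)-one spanning C4, C5 and C6. Its dienolate is a planar aromatic 2-oxidofuran, nucleophilic at C4, that holds the C4 methyl next to C10, so the C10-bound arm C1–C3 can close ring A (C1–C5, C10) on one face only.
Stereochemistry: C9 from the rhodium/(R)-BINAP conjugate addition; C10 from alkylation anti to the C9 group; C4 from C10 through the furanolate; C5 by base equilibration to the trans-decalin; C6 by electron-transfer reduction to the equatorial alcohol; the 12E olefin from a stabilized ylide.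

Key step: step 8

Numbering used in names and comments (core numbering): ring A = C1–C5 + C10, ring B = C5–C10; C4 carries CH3 and the carboxyl carbon, C10 a CH3, C9 the side chain (C11–C15, CH3 on C13), C8 the exocyclic CH2, C6 the oxygen. In the spiro compounds 3–13 the ketal carbon is core C8 and the carbonyl carbon is core C5.
Assumption (step 1): the (R)-BINAP–rhodium catalyst is taken to follow the accepted facial model for cyclohex-2-enone (the (S)-ligand giving (S)-3-substituted cyclohexanones); if the sense proved reversed, the (S)-ligand would be used.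
Assumption: compound 1 is treated as a catalogue compound.

**Step 1**
Reactants: 1 1,4-dioxaspiro[4.5]deca-6,9-dien-8-one; 2 2-[(E)-2-ethoxyethenyl]-4,4,5,5-tetramethyl-1,3,2-dioxaborolane
Product: 3 (10R)-10-[(E)-2-ethoxyethenyl]-1,4-dioxaspiro[4.5]dec-6-en-8-one
Conditions: [Rh(OH)(cod)]2 (cat., cod = cycloocta-1,5-diene), (R)-BINAP, KOH (cat.), dioxane–H2O, 50 °C
Reagents that add atoms: none
Why: Rhodium–BINAP-catalysed asymmetric 1,4-addition of an alkenylboron reagent (Hayashi–Miyaura reaction) should desymmetrize the dienone by adding to one enone only, the ligand setting the new centre (core C9) as R in 3, while the β-ethoxyvinyl group is carried on as a masked CH2–CHO unit.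

**Step 2**
Reactants: 3 (10R)-10-[(E)-2-ethoxyethenyl]-1,4-dioxaspiro[4.5]dec-6-en-8-one
Product: 5 (9S,10S)-10-[(E)-2-ethoxyethenyl]-9-methyl-1,4-dioxaspiro[4.5]dec-6-en-8-one, via lithium dienolate 4 (not isolated)
Conditions: LiN(iPr)2, THF, −78 °C; MeI, −78 → 0 °C
Reagents that add atoms: iodomethane, CI
Why: Kinetic deprotonation at the only sp3 α-carbon (the remaining C=C blocks the other side) gives the cross-conjugated dienolate 4 and its methylation (enolate alkylation) should occur anti to the neighbouring ethoxyvinyl group, although this centre is planarized again in step 3.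

**Step 3**
Reactants: 5 (9S,10S)-10-[(E)-2-ethoxyethenyl]-9-methyl-1,4-dioxaspiro[4.5]dec-6-en-8-one; 6 1-chloro-3-iodopropane
Product: 8 (9S,10S)-9-(3-chloropropyl)-10-[(E)-2-ethoxyethenyl]-9-methyl-1,4-dioxaspiro[4.5]dec-6-en-8-one, via lithium dienolate 7 (not isolated)
Conditions: LiN(iPr)2, THF, −78 °C; 6, DMPU, −78 → 0 °C
Reagents that add atoms: none
Why: Enolate alkylation through dienolate 7 with the iodide end of 6 should form the core C10 quaternary centre with the new chain anti to the adjacent ethoxyvinyl group, so that CH3 ends cis to it, and it leaves the chloride as the latent leaving group for ring A.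

**Step 4**
Reactants: 8 (9S,10S)-9-(3-chloropropyl)-10-[(E)-2-ethoxyethenyl]-9-methyl-1,4-dioxaspiro[4.5]dec-6-en-8-one
Product: 9 (9S,10S)-9-(3-chloropropyl)-10-[(E)-2-ethoxyethenyl]-9-methyl-1,4-dioxaspiro[4.5]decan-8-one
Conditions: [(Ph3P)CuH]6, benzene, H2O (2 equiv), 25 °C
Reagents that add atoms: none
Why: Copper hydride conjugate reduction (Stryker reduction) should saturate only the enone C=C and leave the enol ether, the ketal and the alkyl chloride untouched, giving a ketone that can enolize in one direction only.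

**Step 5**
Reactants: 9 (9S,10S)-9-(3-chloropropyl)-10-[(E)-2-ethoxyethenyl]-9-methyl-1,4-dioxaspiro[4.5]decan-8-one
Product: 11 (9S,10S)-9-(3-chloropropyl)-10-[(E)-2-ethoxyethenyl]-7-hydroxy-9-methyl-1,4-dioxaspiro[4.5]decan-8-one (both C7 epimers), via potassium enolate 10 (not isolated)
Conditions: KN(SiMe3)2, THF, −78 °C; 2-(benzenesulfonyl)-3-phenyloxaziridine, −78 °C; H2O work-up
Reagents that add atoms: 2-(benzenesulfonyl)-3-phenyloxaziridine, O=S(=O)(N1OC1c1ccccc1)c1ccccc1
Why: The potassium enolate 10 can form only toward core C6 because core C10 is quaternary, and its oxidation by the sulfonyloxaziridine (Davis α-hydroxylation) should give the acyloin, whose new carbinol configuration is irrelevant because that centre is planarized in step 8.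

**Step 6**
Reactants: 11 (9S,10S)-9-(3-chloropropyl)-10-[(E)-2-ethoxyethenyl]-7-hydroxy-9-methyl-1,4-dioxaspiro[4.5]decan-8-one; 12 2-(diethoxyphosphoryl)propanoic acid
Product: 13 (9S,10S)-9-(3-chloropropyl)-10-[(E)-2-ethoxyethenyl]-9-methyl-8-oxo-1,4-dioxaspiro[4.5]decan-7-yl 2-(diethoxyphosphoryl)propanoate (diastereomer mixture at C7 and the phosphonate carbon)
Conditions: DCC, DMAP (cat.), CH2Cl2, 0 → 25 °C
Reagents that add atoms: none
Why: Carbodiimide esterification (Steglich conditions) of the secondary acyloin hydroxyl attaches the phosphonopropionate that carries core C4, its methyl group and the carboxyl carbon.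

**Step 7**
Reactants: 13 (9S,10S)-9-(3-chloropropyl)-10-[(E)-2-ethoxyethenyl]-9-methyl-8-oxo-1,4-dioxaspiro[4.5]decan-7-yl 2-(diethoxyphosphoryl)propanoate
Product: 14 (4S,5S)-4-(3-chloropropyl)-5-[(E)-2-ethoxyethenyl]-3,4-dimethyl-4,5,7,7a-tetrahydro-2H-spiro[1-benzofuran-6,2'-[1,3]dioxolan]-2-one (both C7a epimers)
Conditions: NaH, THF, 0 → 65 °C
Reagents that add atoms: none
Why: Intramolecular Horner–Wadsworth–Emmons olefination of the core C5 ketone by the tethered phosphonate should close the five-membered ring to the α-methylbutenolide, the ring itself fixing the carboxyl carbon syn to C6 across the new C4=C5 bond.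

**Step 8**
Reactants: 14 (4S,5S)-4-(3-chloropropyl)-5-[(E)-2-ethoxyethenyl]-3,4-dimethyl-4,5,7,7a-tetrahydro-2H-spiro[1-benzofuran-6,2'-[1,3]dioxolan]-2-one
Product: 16 tricyclic enol lactone (ring A closed; C4 carboxyl esterified by the enol oxygen on C6; C5=C6; C8 dioxolane; C9 (E)-2-ethoxyethenyl; 4S,9S,10S in core numbering), via lithium 2-oxidofuran 15 (not isolated)
Conditions: LiN(SiMe3)2, THF–DMPU, NaI (cat.), −78 → 25 °C
Reagents that add atoms: none
Why: γ-Deprotonation of the butenolide at C6 gives the aromatic lithium 2-oxidofuran 15, whose α-carbon C4 displaces chloride from C3 of the C10-bound arm in an iodide-assisted SN2 reaction, forming the C3–C4 bond. The closest known reaction type is the kinetic α-C-alkylation of butenolide dienolates to α,α-disubstituted β,γ-unsaturated lactones, used here as an intramolecular enolate cycloalkylation. Ring A closes in the 6-exo-tet mode with the enolate C4=C(O–) bond outside the new ring (6-(enolexo)-exo-tet). The only new stereocentre, quaternary C4, is controlled by the C10 stereocentre: in the planar furanolate the C4 methyl lies in the ring plane next to C10 and the carboxyl carbon is tied to O6, and the three-carbon arm can reach C4 only from the face on which it leaves C10, so the C4 methyl must end cis to the C10 methyl and the carboxyl carbon equatorial. The step needs C4- over C6- and O-alkylation, which is secured by the known kinetic α-preference of lithium butenolide dienolates toward alkyl halides, by the eight-membered ring that O-alkylation would require, and by the low temperature. C5 and C6 remain trigonal in the enol lactone, so nothing else is fixed or lost in this step.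

**Step 9**
Reactants: 16 tricyclic enol lactone
Product: 18 methyl (1S,4aS,5S,8aS)-5-[(E)-2-ethoxyethenyl]-1,4a-dimethyl-8-oxooctahydro-1H-spiro[naphthalene-6,2'-[1,3]dioxolane]-1-carboxylate (trans-fused), via sodium enolate 17 (not isolated)
Conditions: NaOMe (0.2 equiv), MeOH, 0 → 25 °C
Reagents that add atoms: methanol, CO
Why: Methoxide opens the enol lactone, which is an acylating enol ester, to the methyl ester and the C6 ketone enolate 17, and protonation at C5 under the equilibrating conditions should give the more stable trans-fused decalone with C5–H anti to the C10 methyl (transesterification followed by thermodynamic epimerization).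

**Step 10**
Reactants: 18 methyl (1S,4aS,5S,8aS)-5-[(E)-2-ethoxyethenyl]-1,4a-dimethyl-8-oxooctahydro-1H-spiro[naphthalene-6,2'-[1,3]dioxolane]-1-carboxylate
Product: 19 methyl (1S,4aR,5S,8R,8aS)-5-[(E)-2-ethoxyethenyl]-8-hydroxy-1,4a-dimethyloctahydro-1H-spiro[naphthalene-6,2'-[1,3]dioxolane]-1-carboxylate
Conditions: SmI2, THF, H2O, Et3N, 0 °C
Reagents that add atoms: none
Why: Electron-transfer reduction by divalent samarium, like dissolving-metal reduction of ketones flanked by axial methyl groups (the 11-oxo steroid case), should give the thermodynamically preferred equatorial alcohol with C6–OH cis to C5–H, whereas a hydride reagent would attack the open face and give the axial epimer.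

**Step 11**
Reactants: 19 methyl (1S,4aR,5S,8R,8aS)-5-[(E)-2-ethoxyethenyl]-8-hydroxy-1,4a-dimethyloctahydro-1H-spiro[naphthalene-6,2'-[1,3]dioxolane]-1-carboxylate
Product: 20 methyl (1S,4aR,5S,8R,8aS)-8-(acetyloxy)-5-[(E)-2-ethoxyethenyl]-1,4a-dimethyloctahydro-1H-spiro[naphthalene-6,2'-[1,3]dioxolane]-1-carboxylate
Conditions: Ac2O, Et3N, DMAP (cat.), CH2Cl2, 25 °C
Reagents that add atoms: acetic anhydride, CC(=O)OC(C)=O
Why: DMAP-catalysed acetylation of the secondary alcohol is placed before any acid treatment so that the hydroxyl cannot lactonize onto the neighbouring ester.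

**Step 12**
Reactants: 20 methyl (1S,4aR,5S,8R,8aS)-8-(acetyloxy)-5-[(E)-2-ethoxyethenyl]-1,4a-dimethyloctahydro-1H-spiro[naphthalene-6,2'-[1,3]dioxolane]-1-carboxylate
Product: 21 methyl (1S,4aR,5S,8R,8aS)-8-(acetyloxy)-1,4a-dimethyl-5-(2-oxoethyl)octahydro-1H-spiro[naphthalene-6,2'-[1,3]dioxolane]-1-carboxylate
Conditions: 0.1 M HCl, THF–H2O, 0 °C
Reagents that add atoms: water, O
Why: Acid-catalysed enol ether hydrolysis is much faster than cleavage of the hindered dioxolane and should unmask the C12 aldehyde alone.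

**Step 13**
Reactants: 21 methyl (1S,4aR,5S,8R,8aS)-8-(acetyloxy)-1,4a-dimethyl-5-(2-oxoethyl)octahydro-1H-spiro[naphthalene-6,2'-[1,3]dioxolane]-1-carboxylate; 22 2-(triphenyl-λ5-phosphanylidene)propanal
Product: 23 methyl (1S,4aR,5S,8R,8aS)-8-(acetyloxy)-1,4a-dimethyl-5-[(2E)-3-methyl-4-oxobut-2-en-1-yl]octahydro-1H-spiro[naphthalene-6,2'-[1,3]dioxolane]-1-carboxylate
Conditions: toluene, 80 °C
Reagents that add atoms: none
Why: Wittig olefination with the stabilized formyl ylide should convert the aldehyde into the trisubstituted enal with E geometry, which is the normal outcome for stabilized ylides, and the ylide is too unreactive to touch ester, acetate or ketal.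

**Step 14**
Reactants: 23 methyl (1S,4aR,5S,8R,8aS)-8-(acetyloxy)-1,4a-dimethyl-5-[(2E)-3-methyl-4-oxobut-2-en-1-yl]octahydro-1H-spiro[naphthalene-6,2'-[1,3]dioxolane]-1-carboxylate
Product: 24 methyl (1S,4aR,5S,8R,8aS)-8-(acetyloxy)-1,4a-dimethyl-5-[(2E)-3-methyl-4-oxobut-2-en-1-yl]-6-oxodecahydronaphthalene-1-carboxylate
Conditions: 2 M HCl, THF, 40 °C
Reagents that add atoms: water, O
Why: Aqueous acid hydrolysis of the dioxolane frees the C8 ketone, and C9 next to it already holds the equatorial side chain that is also the thermodynamically preferred arrangement, so enolization cannot scramble it.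

**Step 15**
Reactants: 24 methyl (1S,4aR,5S,8R,8aS)-8-(acetyloxy)-1,4a-dimethyl-5-[(2E)-3-methyl-4-oxobut-2-en-1-yl]-6-oxodecahydronaphthalene-1-carboxylate
Product: 25 methyl (1S,4aS,5R,8R,8aS)-8-(acetyloxy)-1,4a-dimethyl-6-methylidene-5-[(2E)-3-methylpenta-2,4-dien-1-yl]decahydronaphthalene-1-carboxylate
Conditions: Zn, CH2Br2, TiCl4, THF–CH2Cl2, 0 → 25 °C
Reagents that add atoms: dibromomethane, BrCBr
Why: Non-basic titanium–zinc methylenation (Takai–Lombardo reaction) should convert the hindered β-acetoxy ketone and the enal carbonyl into C=CH2 in one operation without β-elimination of acetate or attack on the two esters, and it creates no stereocentre.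

**Compound list**
1 | 1,4-dioxaspiro[4.5]deca-6,9-dien-8-one (p-benzoquinone mono(ethylene ketal)) | O=C1C=CC2(OCCO2)C=C1 | starting material
2 | 2-[(E)-2-ethoxyethenyl]-4,4,5,5-tetramethyl-1,3,2-dioxaborolane | CCO/C=C/B1OC(C)(C)C(C)(C)O1 | starting material
3 | (10R)-10-[(E)-2-ethoxyethenyl]-1,4-dioxaspiro[4.5]dec-6-en-8-one | CCO/C=C/[C@@H]1C2(OCCO2)C=CC(=O)C1 | intermediate
4 | lithium dienolate of 3 (O–Li on C8; C8=C9 and C6=C7) | CCO/C=C/[C@@H]1C2(OCCO2)C=CC([O-])=C1.[Li+] | intermediate
5 | (9S,10S)-10-[(E)-2-ethoxyethenyl]-9-methyl-1,4-dioxaspiro[4.5]dec-6-en-8-one (9-CH3 trans to the C10 group) | CCO/C=C/[C@@H]1C2(OCCO2)C=CC(=O)[C@H]1C | intermediate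
6 | 1-chloro-3-iodopropane | ClCCCI | starting material
7 | lithium dienolate of 5 | CCO/C=C/[C@@H]1C2(OCCO2)C=CC([O-])=C1C.[Li+] | intermediate
8 | (9S,10S)-9-(3-chloropropyl)-10-[(E)-2-ethoxyethenyl]-9-methyl-1,4-dioxaspiro[4.5]dec-6-en-8-one | CCO/C=C/[C@@H]1C2(OCCO2)C=CC(=O)[C@@]1(C)CCCCl | intermediate
9 | (9S,10S)-9-(3-chloropropyl)-10-[(E)-2-ethoxyethenyl]-9-methyl-1,4-dioxaspiro[4.5]decan-8-one | CCO/C=C/[C@@H]1C2(OCCO2)CCC(=O)[C@@]1(C)CCCCl | intermediate
10 | potassium enolate of 9 (C7=C8–OK) | CCO/C=C/[C@@H]1C2(OCCO2)CC=C([O-])[C@@]1(C)CCCCl.[K+] | intermediate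
11 | (9S,10S)-9-(3-chloropropyl)-10-[(E)-2-ethoxyethenyl]-7-hydroxy-9-methyl-1,4-dioxaspiro[4.5]decan-8-one (both C7 epimers) | CCO/C=C/[C@@H]1C2(OCCO2)CC(O)C(=O)[C@@]1(C)CCCCl | intermediate
12 | 2-(diethoxyphosphoryl)propanoic acid (racemic) | CCOP(=O)(OCC)C(C)C(=O)O | starting material
13 | (9S,10S)-9-(3-chloropropyl)-10-[(E)-2-ethoxyethenyl]-9-methyl-8-oxo-1,4-dioxaspiro[4.5]decan-7-yl 2-(diethoxyphosphoryl)propanoate (diastereomer mixture) | CCO/C=C/[C@@H]1C2(OCCO2)CC(OC(=O)C(C)P(=O)(OCC)OCC)C(=O)[C@@]1(C)CCCCl | intermediate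
14 | (4S,5S)-4-(3-chloropropyl)-5-[(E)-2-ethoxyethenyl]-3,4-dimethyl-4,5,7,7a-tetrahydro-2H-spiro[1-benzofuran-6,2'-[1,3]dioxolan]-2-one (both C7a epimers) | CCO/C=C/[C@@H]1C2(OCCO2)CC3OC(=O)C(C)=C3[C@@]1(C)CCCCl | intermediate
15 | lithium 2-oxidofuran (dienolate) of 14 | CCO/C=C/[C@@H]1C2(OCCO2)Cc3oc([O-])c(C)c3[C@@]1(C)CCCCl.[Li+] | intermediate
16 | tricyclic enol lactone: ring A closed, C4 carboxyl esterified by the C6 enol oxygen (C5=C6), C8 dioxolane, C9 (E)-2-ethoxyethenyl, 4S,9S,10S (core numbering) | CCO/C=C/[C@@H]1C2(OCCO2)CC3=C4[C@@]1(C)CCC[C@]4(C)C(=O)O3 | intermediate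
17 | sodium enolate (C5=C6–ONa) of 18 | CCO/C=C/[C@@H]1C2(OCCO2)CC([O-])=C3[C@@]1(C)CCC[C@]3(C)C(=O)OC.[Na+] | intermediate
18 | methyl (1S,4aS,5S,8aS)-5-[(E)-2-ethoxyethenyl]-1,4a-dimethyl-8-oxooctahydro-1H-spiro[naphthalene-6,2'-[1,3]dioxolane]-1-carboxylate | CCO/C=C/[C@@H]1C2(OCCO2)CC(=O)[C@H]3[C@@]1(C)CCC[C@]3(C)C(=O)OC | intermediate
19 | methyl (1S,4aR,5S,8R,8aS)-5-[(E)-2-ethoxyethenyl]-8-hydroxy-1,4a-dimethyloctahydro-1H-spiro[naphthalene-6,2'-[1,3]dioxolane]-1-carboxylate | CCO/C=C/[C@@H]1C2(OCCO2)C[C@@H](O)[C@H]3[C@@]1(C)CCC[C@]3(C)C(=O)OC | intermediate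
20 | methyl (1S,4aR,5S,8R,8aS)-8-(acetyloxy)-5-[(E)-2-ethoxyethenyl]-1,4a-dimethyloctahydro-1H-spiro[naphthalene-6,2'-[1,3]dioxolane]-1-carboxylate | CCO/C=C/[C@@H]1C2(OCCO2)C[C@@H](OC(C)=O)[C@H]3[C@@]1(C)CCC[C@]3(C)C(=O)OC | intermediate
21 | methyl (1S,4aR,5S,8R,8aS)-8-(acetyloxy)-1,4a-dimethyl-5-(2-oxoethyl)octahydro-1H-spiro[naphthalene-6,2'-[1,3]dioxolane]-1-carboxylate | O=CC[C@@H]1C2(OCCO2)C[C@@H](OC(C)=O)[C@H]3[C@@]1(C)CCC[C@]3(C)C(=O)OC | intermediate
22 | 2-(triphenyl-λ5-phosphanylidene)propanal | CC(C=O)=P(c1ccccc1)(c1ccccc1)c1ccccc1 | starting material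
23 | methyl (1S,4aR,5S,8R,8aS)-8-(acetyloxy)-1,4a-dimethyl-5-[(2E)-3-methyl-4-oxobut-2-en-1-yl]octahydro-1H-spiro[naphthalene-6,2'-[1,3]dioxolane]-1-carboxylate | O=C/C(C)=C/C[C@@H]1C2(OCCO2)C[C@@H](OC(C)=O)[C@H]3[C@@]1(C)CCC[C@]3(C)C(=O)OC | intermediate
24 | methyl (1S,4aR,5S,8R,8aS)-8-(acetyloxy)-1,4a-dimethyl-5-[(2E)-3-methyl-4-oxobut-2-en-1-yl]-6-oxodecahydronaphthalene-1-carboxylate | O=C/C(C)=C/C[C@@H]1C(=O)C[C@@H](OC(C)=O)[C@H]2[C@@]1(C)CCC[C@]2(C)C(=O)OC | intermediate
25 | methyl (1S,4aS,5R,8R,8aS)-8-(acetyloxy)-1,4a-dimethyl-6-methylidene-5-[(2E)-3-methylpenta-2,4-dien-1-yl]decahydronaphthalene-1-carboxylate | C=C/C(C)=C/C[C@@H]1C(=C)C[C@@H](OC(C)=O)[C@H]2[C@@]1(C)CCC[C@]2(C)C(=O)OC | target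

**Totals and risks**
Total step count: 15. Longest linear sequence: 15 steps (from 1).

Steps most likely to fail:

Step 8. The ring closure creates a quaternary carbon with a developing 1,3-diaxial methyl pair, so displacement of chloride may be slow and alkylation at C6 or decay of the dienolate may compete. Fallback, from 14 back to 16: Kornblum oxidation (NaI, NaHCO3, DMSO, 100 °C) would turn the chloropropyl arm into the aldehyde analogue of 14 F1. LiN(SiMe3)2 at −78 °C should then add the same furanolate carbon C4 to the far more electrophilic aldehyde (intramolecular aldol addition) to give the 3-hydroxy derivative of enol lactone 16 F2. Acylation with PhOC(S)Cl (pyridine, DMAP) would give the O-phenyl thionocarbonate of F2 F3, and Barton–McCombie deoxygenation (Bu3SnH, AIBN, toluene, 80 °C) would return 16.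

Step 10. Hydrogen may be delivered to C6 from the wrong face, or the new alkoxide may cyclize onto the neighbouring ester. Fallback, from 18 back to 20: NaBH4 (MeOH, 0 °C) should attack the open face and give the axial alcohol methyl (1S,4aR,5S,8S,8aS)-5-[(E)-2-ethoxyethenyl]-8-hydroxy-1,4a-dimethyloctahydro-1H-spiro[naphthalene-6,2'-[1,3]dioxolane]-1-carboxylate F4, which cannot reach the ester. Mitsunobu inversion with acetic acid (PPh3, DIAD, toluene) would then give acetate 20 directly.

Step 15. Methylenation of the hindered ketone may stay incomplete, or the Lewis-acidic medium may cause loss of acetic acid or oligomerization of the dienyl system while both carbonyls are being converted. Fallback, from 24 back to 25: Wittig methylenation of the aldehyde alone (Ph3P=CH2 from Ph3PCH3Br and KN(SiMe3)2, THF, −78 °C) would give the dienyl ketone methyl (1S,4aR,5S,8R,8aS)-8-(acetyloxy)-1,4a-dimethyl-5-[(2E)-3-methylpenta-2,4-dien-1-yl]-6-oxodecahydronaphthalene-1-carboxylate F5. The ketone alone would then be methylenated with Zn, CH2Br2 and TiCl4 to give 25.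

**Further compounds**
F1 | step 8 | aldehyde analogue of 14 (CH2CH2CHO in place of CH2CH2CH2Cl) | CCO/C=C/[C@@H]1C2(OCCO2)CC3OC(=O)C(C)=C3[C@@]1(C)CCC=O
F2 | step 8 | 3-hydroxy derivative of enol lactone 16 (both C3 epimers) | CCO/C=C/[C@@H]1C2(OCCO2)CC3=C4[C@@]1(C)CCC(O)[C@]4(C)C(=O)O3
F3 | step 8 | O-phenyl thionocarbonate of F2 | CCO/C=C/[C@@H]1C2(OCCO2)CC3=C4[C@@]1(C)CCC(OC(=S)Oc5ccccc5)[C@]4(C)C(=O)O3
F4 | step 10 | methyl (1S,4aR,5S,8S,8aS)-5-[(E)-2-ethoxyethenyl]-8-hydroxy-1,4a-dimethyloctahydro-1H-spiro[naphthalene-6,2'-[1,3]dioxolane]-1-carboxylate | CCO/C=C/[C@@H]1C2(OCCO2)C[C@H](O)[C@H]3[C@@]1(C)CCC[C@]3(C)C(=O)OC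
F5 | step 15 | methyl (1S,4aR,5S,8R,8aS)-8-(acetyloxy)-1,4a-dimethyl-5-[(2E)-3-methylpenta-2,4-dien-1-yl]-6-oxodecahydronaphthalene-1-carboxylate | C=C/C(C)=C/C[C@@H]1C(=O)C[C@@H](OC(C)=O)[C@H]2[C@@]1(C)CCC[C@]2(C)C(=O)OC
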